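- Numbering: ring A (the trione ring) is numbered 1 to 6, with butanoyl on position 1, the methyl/prenyl quaternary carbon at position 3, the bridging methylene on position 5 and oxygen on positions 2, 4 and 6; ring B is the aspidinol ring.
- Cuts, in order: the bond from position 5 to the bridging methylene (trione 12 plus an ortho-quinone methide from aspidinol), the oxygen at position 6 (back to a ring methylene through a vinylogous thioester), the 1–2 and 1–6 bonds of ring A (six- to five-membered ring), and last the bond from position 3 to the prenyl group.
- Forward: prenylation of 2-methylcyclopentane-1,3-dione, then one-carbon ring expansion with 1-diazopentan-2-one creates ring A; position 6 is raised to the ketone level by dehydrogenation, thiol addition, a second dehydrogenation and hydrolysis, sulfur serving as a soft, exchangeable stand-in for oxygen; ring B is made separately and joined last at position 5.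
- Enabling feature: position 3 sits between the carbonyl carbons 2 and 4 exactly like carbon 2 of a 2,2-disubstituted cyclic 1,3-dione, and the acyl-bearing position 1 next to position 2 is where a diazoketone carbon lands after insertion beside a ketone.
- Stereochemistry: the only stereocentre, position 3 (R in the target), is fixed in the ring expansion by catalyst choice between two enantiotopic carbonyls; being quaternary it cannot epimerise afterwards.

Key step: step 3

Remark: enolised compounds are drawn in one tautomer each and CIP descriptors refer to that tautomer; the spatial arrangement at the quaternary carbon is identical in 6 to 12 and in 18.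

**Route**

Step 1
Reactants: 1 2-methylcyclopentane-1,3-dione; 2 prenyl bromide (1-bromo-3-methylbut-2-ene)
Product: 3 2-methyl-2-(3-methylbut-2-en-1-yl)cyclopentane-1,3-dione
Conditions: NaOH (1 M aq, 1.05 equiv), Bu4NI (5 mol%), rt; dilute HCl wash to hydrolyse any enol ether
Reagents that add atoms: none
Why: SN2 C-alkylation of the 1,3-dione enolate by the allylic bromide in water, where hydrogen bonding to the enolate oxygens favours carbon over oxygen attack, should give the achiral quaternary dione.

Step 2
Reactants: 4 butanoyl chloride
Product: 5 1-diazopentan-2-one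
Conditions: TMSCHN2 (2 M in hexanes, 2 equiv), THF/MeCN 1:1, 0 °C to rt; concentrate without aqueous work-up
Reagents that add atoms: trimethylsilyldiazomethane, C[Si](C)(C)C=[N+]=[N-]
Why: C-acylation of the silyl diazomethane by the acid chloride (the diazoketone-forming stage of the Arndt–Eistert sequence), with chloride removing silicon, should give the terminal diazoketone.

Step 3
Reactants: 3 2-methyl-2-(3-methylbut-2-en-1-yl)cyclopentane-1,3-dione; 5 1-diazopentan-2-one
Product: 6 (2S)-4-butanoyl-3-hydroxy-2-methyl-2-(3-methylbut-2-en-1-yl)cyclohex-3-en-1-one (enol form of the ring-expanded acyl dione)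
Conditions: Sc(OTf)3 (10 mol%), chiral N,N'-dioxide ligand (bis-N-oxide of the propane-1,3-diyl-linked bis-pipecolic acid 2,6-diisopropylanilide, 12 mol%, the enantiomer that gives 6, found by trying both), 4 Å MS, CH2Cl2, −20 °C, slow addition of 5 (1.1 equiv)
Reagents that add atoms: none
Why: Proposed new method: the chiral Sc(OTf)3/N,N'-dioxide Lewis acid binds one of the two enantiotopic carbonyls of 3, the diazo carbon of 5 adds to it, and the diazonium alkoxide collapses by 1,2-shift of the ring methylene with loss of dinitrogen, forming the 1–2 and 1–6 bonds of ring A; the closest known reaction type is the Lewis acid-catalysed enantioselective homologation of cyclic ketones with α-diazo esters (Tiffeneau–Demjanov-type ring expansion), which has not been shown for a diazoketone on a prochiral 1,3-dione. Ring A is not closed by a cyclisation but arises by one-carbon enlargement of the five-membered ring through that 1,2-shift. The single new stereocentre at position 3 is decided only by which carbonyl is homologated (the pro-R carbonyl must react), a choice made by the ligand sphere around scandium while the diazoketone approaches the carbonyl face anti to the larger prenyl group; the ligand's sense of induction is not assigned in advance. The step needs migration of the ring methylene rather than of the quaternary carbon, and the substrate secures this because that carbon carries the second carbonyl, is electron-poor and migrates poorly. It also needs a single homologation, which should follow because only the cyclopentanedione is strained and the new acyl ketone enolises at once, deactivating the carbonyl at position 2, while the six-membered ketone at position 4 is less electrophilic.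

Step 4
Reactants: 6 (2S)-4-butanoyl-3-hydroxy-2-methyl-2-(3-methylbut-2-en-1-yl)cyclohex-3-en-1-one
Product: 9 (6S)-4-butanoyl-5-hydroxy-6-methyl-6-(3-methylbut-2-en-1-yl)cyclohexa-2,4-dien-1-one, via ring selenide 7 (not isolated), via ring selenoxide 8 (not isolated)
Conditions: NaH (1.05 equiv), THF, 0 °C; PhSeCl (1.05 equiv), −78 °C to 0 °C; then NaIO4 (2.5 equiv), THF/H2O, 0 °C to rt
Reagents that add atoms: none
Why: α-Selenenylation of the β-diketone enolate at position 1 followed by selenoxide syn-elimination, which can only take a hydrogen from position 6, should give the 2-acyl enone that tautomerises through the acidic hydrogen at position 5 to the conjugated dienone, the enolate-selective selenium transfer and periodate sparing the prenyl alkene.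

Step 5
Reactants: 9 (6S)-4-butanoyl-5-hydroxy-6-methyl-6-(3-methylbut-2-en-1-yl)cyclohexa-2,4-dien-1-one
Product: 10 (2S)-4-butanoyl-3-hydroxy-2-methyl-2-(3-methylbut-2-en-1-yl)-5-(phenylsulfanyl)cyclohex-3-en-1-one (both epimers at the sulfur-bearing carbon)
Conditions: PhSH (1.2 equiv), Et3N (10 mol%), CH2Cl2, rt, under nitrogen, dark
Reagents that add atoms: thiophenol, Sc1ccccc1
Why: Thia-Michael addition of the soft thiolate to position 6, the β-carbon of the enone built on the ketone at position 4, should proceed even with the acidic enol present, and the new sulfur-bearing centre is erased in step 6.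

Step 6
Reactants: 10 (2S)-4-butanoyl-3-hydroxy-2-methyl-2-(3-methylbut-2-en-1-yl)-5-(phenylsulfanyl)cyclohex-3-en-1-one
Product: 12 (4R)-2-butanoyl-3,5-dihydroxy-4-methyl-4-(3-methylbut-2-en-1-yl)cyclohexa-2,5-dien-1-one, via vinylogous thioester 11 (not isolated)
Conditions: DDQ (1.1 equiv), 1,4-dioxane, rt; filter; then 2 M aq HCl/THF, 40 °C
Reagents that add atoms: water, O
Why: DDQ dehydrogenation by hydride abstraction at position 6, activated by the sulfur lone pair and the adjacent enol (the reaction type that turns thiochromanones into thiochromones), should give the vinylogous thioester, and aqueous acid then replaces phenylthio by hydroxyl through addition–elimination at position 6 without touching the quaternary carbon.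

Step 7
Reactants: 13 2-methylbenzene-1,3,5-triol (2-methylphloroglucinol); 4 butanoyl chloride
Product: 14 1-(2,4,6-trihydroxy-3-methylphenyl)butan-1-one
Conditions: AlCl3 (3.5 equiv), PhNO2/CH2Cl2, 0 °C to 40 °C; aq HCl work-up
Reagents that add atoms: none
Why: Friedel–Crafts acylation of the highly activated ring at one of its two equivalent free positions should give a single ketone, whose chelated carbonyl deactivates the ring against a second acylation.

Step 8
Reactants: 14 1-(2,4,6-trihydroxy-3-methylphenyl)butan-1-one
Product: 15 aspidinol [1-(2,6-dihydroxy-4-methoxy-3-methylphenyl)butan-1-one]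
Conditions: Me2SO4 (1.0 equiv), K2CO3 (1.0 equiv), acetone, rt
Reagents that add atoms: dimethyl sulfate, COS(=O)(=O)OC
Why: Williamson O-methylation should select the most acidic, non-chelated hydroxyl para to the acyl group, because both ortho hydroxyls are tied up in hydrogen bonds to the ketone.

Step 9
Reactants: 15 aspidinol [1-(2,6-dihydroxy-4-methoxy-3-methylphenyl)butan-1-one]
Product: 16 1-{3-[(dimethylamino)methyl]-2,6-dihydroxy-4-methoxy-5-methylphenyl}butan-1-one
Conditions: Me2NH (40% aq, 1.5 equiv) premixed with CH2O (37% aq, 1.1 equiv), EtOH, 0 °C to rt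
Reagents that add atoms: formaldehyde, C=O; dimethylamine, CNC
Why: The phenolic Mannich reaction can only occur at the single unsubstituted ring carbon between hydroxyl and methoxy, and premixing formaldehyde with excess amine should suppress methylene-bis-phenol formation.

Step 10
Reactants: 12 (4R)-2-butanoyl-3,5-dihydroxy-4-methyl-4-(3-methylbut-2-en-1-yl)cyclohexa-2,5-dien-1-one; 16 1-{3-[(dimethylamino)methyl]-2,6-dihydroxy-4-methoxy-5-methylphenyl}butan-1-one
Product: 18 (4R)-2-butanoyl-6-[(3-butanoyl-2,4-dihydroxy-6-methoxy-5-methylphenyl)methyl]-3,5-dihydroxy-4-methyl-4-(3-methylbut-2-en-1-yl)cyclohexa-2,5-dien-1-one (the target), via ortho-quinone methide 17 (not isolated)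
Conditions: 1,4-dioxane, 90 °C, under nitrogen
Reagents that add atoms: none
Why: The acidic trione protonates the benzylic amine, loss of dimethylamine should release the ortho-quinone methide, and position 5, the only unsubstituted nucleophilic carbon of 12, adds to its methylidene carbon in a Michael reaction that rearomatises ring B and leaves the quaternary stereocentre untouched.

**Compound list**

1 | 2-methylcyclopentane-1,3-dione | CC1C(=O)CCC1=O | starting material
2 | prenyl bromide (1-bromo-3-methylbut-2-ene) | CC(C)=CCBr | starting material
3 | 2-methyl-2-(3-methylbut-2-en-1-yl)cyclopentane-1,3-dione | CC(C)=CCC1(C)C(=O)CCC1=O | intermediate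
4 | butanoyl chloride | CCCC(=O)Cl | starting material
5 | 1-diazopentan-2-one | CCCC(=O)C=[N+]=[N-] | intermediate
6 | (2S)-4-butanoyl-3-hydroxy-2-methyl-2-(3-methylbut-2-en-1-yl)cyclohex-3-en-1-one | CCCC(=O)C1=C(O)[C@](C)(CC=C(C)C)C(=O)CC1 | intermediate
7 | (2R)-4-butanoyl-2-methyl-2-(3-methylbut-2-en-1-yl)-4-(phenylselanyl)cyclohexane-1,3-dione (both epimers at the selenium-bearing carbon) | CCCC(=O)C1([Se]c2ccccc2)C(=O)[C@](C)(CC=C(C)C)C(=O)CC1 | intermediate
8 | (2R)-4-butanoyl-2-methyl-2-(3-methylbut-2-en-1-yl)-4-(phenylseleninyl)cyclohexane-1,3-dione | CCCC(=O)C1([Se](=O)c2ccccc2)C(=O)[C@](C)(CC=C(C)C)C(=O)CC1 | intermediate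
9 | (6S)-4-butanoyl-5-hydroxy-6-methyl-6-(3-methylbut-2-en-1-yl)cyclohexa-2,4-dien-1-one | CCCC(=O)C1=C(O)[C@](C)(CC=C(C)C)C(=O)C=C1 | intermediate
10 | (2S)-4-butanoyl-3-hydroxy-2-methyl-2-(3-methylbut-2-en-1-yl)-5-(phenylsulfanyl)cyclohex-3-en-1-one (both epimers at the sulfur-bearing carbon) | CCCC(=O)C1=C(O)[C@](C)(CC=C(C)C)C(=O)CC1Sc1ccccc1 | intermediate
11 | (2R)-4-butanoyl-2-methyl-2-(3-methylbut-2-en-1-yl)-5-(phenylsulfanyl)cyclohex-4-ene-1,3-dione | CCCC(=O)C1=C(Sc2ccccc2)CC(=O)[C@@](C)(CC=C(C)C)C1=O | intermediate
12 | (4R)-2-butanoyl-3,5-dihydroxy-4-methyl-4-(3-methylbut-2-en-1-yl)cyclohexa-2,5-dien-1-one | CCCC(=O)C1=C(O)[C@](C)(CC=C(C)C)C(O)=CC1=O | intermediate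
13 | 2-methylbenzene-1,3,5-triol (2-methylphloroglucinol) | Cc1c(O)cc(O)cc1O | starting material
14 | 1-(2,4,6-trihydroxy-3-methylphenyl)butan-1-one | CCCC(=O)c1c(O)cc(O)c(C)c1O | intermediate
15 | aspidinol, 1-(2,6-dihydroxy-4-methoxy-3-methylphenyl)butan-1-one | CCCC(=O)c1c(O)cc(OC)c(C)c1O | intermediate
16 | 1-{3-[(dimethylamino)methyl]-2,6-dihydroxy-4-methoxy-5-methylphenyl}butan-1-one | CCCC(=O)c1c(O)c(CN(C)C)c(OC)c(C)c1O | intermediate
17 | 2-butanoyl-3-hydroxy-5-methoxy-4-methyl-6-methylidenecyclohexa-2,4-dien-1-one | CCCC(=O)C1=C(O)C(C)=C(OC)C(=C)C1=O | intermediate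
18 | (4R)-2-butanoyl-6-[(3-butanoyl-2,4-dihydroxy-6-methoxy-5-methylphenyl)methyl]-3,5-dihydroxy-4-methyl-4-(3-methylbut-2-en-1-yl)cyclohexa-2,5-dien-1-one | CCCC(=O)C1=C(O)[C@](C)(CC=C(C)C)C(O)=C(Cc2c(O)c(C(=O)CCC)c(O)c(C)c2OC)C1=O | target

**Count**

Total step count: 10.
Longest linear sequence: 6 steps (steps 1, 3, 4, 5, 6, 10 from 1; equally steps 2, 3, 4, 5, 6, 10 from 4). The ring B branch (steps 7, 8, 9, 10) is 4 steps.

**Steps most likely to fail**

Step 3. The diazoketone may lose nitrogen at the Lewis acid before it adds, addition may stop at the diazo aldol stage, the quaternary carbon may migrate in competition, the enolised product may bind scandium and stall turnover, or discrimination between the two carbonyls may be poor. The fallback uses known chemistry and sets out from 14. Dearomatising C-prenylation of 14 with prenyl bromide 2 (NaOMe, MeOH, 0 °C) at the methyl-bearing ring carbon should give the racemic trione F1, to be separated from the aromatic C-prenyl isomer. Resolution of F1 by preparative HPLC on a chiral stationary phase returns to the route at 12; steps 1 to 6 are then not needed.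

Step 6. The quinone may oxidise at sulfur, thiophenol may be lost by retro-Michael reaction instead of hydride abstraction at position 6, or slow hydrolysis in acid may let the prenyl group cyclise onto an enol oxygen. The fallback sets out from 10 and replaces hydride abstraction by a syn-elimination. The sodium enolate of 10 (NaH, THF) is selenenylated with PhSeCl at −78 °C to the ring selenide F2, in which selenium is expected to enter trans to the phenylthio group and so cis to the hydrogen on the sulfur-bearing carbon. Oxidation at selenium in preference to the aryl sulfide (H2O2, 1 equiv, pyridine, CH2Cl2, 0 °C) gives the selenoxide F3, whose syn-elimination toward that hydrogen returns to the route at 11, which is hydrolysed as in step 6.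

Step 10. Release of the quinone methide may be slow, it may dimerise, or the adduct may suffer O-alkylation or cyclodehydration to a xanthene. The fallback reverses the roles of the partners and sets out from 12. A Mannich reaction of 12 at position 5 (CH2O, Me2NH, EtOH) should give the aminomethyl trione F4. Heating F4 with aspidinol 15 in dioxane releases dimethylamine to form the methylidene trione F5, which the free ring carbon of 15 attacks in a Friedel–Crafts-type Michael addition, returning to the route at 18.

**Further compounds**

F1 | step 3 | racemic 2-butanoyl-3,5-dihydroxy-4-methyl-4-(3-methylbut-2-en-1-yl)cyclohexa-2,5-dien-1-one | CCCC(=O)C1=C(O)C(C)(CC=C(C)C)C(O)=CC1=O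
F2 | step 6 | (2R)-4-butanoyl-2-methyl-2-(3-methylbut-2-en-1-yl)-4-(phenylselanyl)-5-(phenylsulfanyl)cyclohexane-1,3-dione | CCCC(=O)C1([Se]c2ccccc2)C(=O)[C@](C)(CC=C(C)C)C(=O)CC1Sc1ccccc1
F3 | step 6 | (2R)-4-butanoyl-2-methyl-2-(3-methylbut-2-en-1-yl)-4-(phenylseleninyl)-5-(phenylsulfanyl)cyclohexane-1,3-dione | CCCC(=O)C1([Se](=O)c2ccccc2)C(=O)[C@](C)(CC=C(C)C)C(=O)CC1Sc1ccccc1
F4 | step 10 | (4R)-2-butanoyl-6-[(dimethylamino)methyl]-3,5-dihydroxy-4-methyl-4-(3-methylbut-2-en-1-yl)cyclohexa-2,5-dien-1-one | CCCC(=O)C1=C(O)[C@](C)(CC=C(C)C)C(O)=C(CN(C)C)C1=O
F5 | step 10 | (4S)-2-butanoyl-3-hydroxy-4-methyl-6-methylidene-4-(3-methylbut-2-en-1-yl)cyclohex-2-ene-1,5-dione | CCCC(=O)C1=C(O)[C@](C)(CC=C(C)C)C(=O)C(=C)C1=O
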